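**Retrosynthetic overview**

1. The strategy rests on ring A: its C5–C8 edge carries OH, OMe, OH, OMe in this order. This is the oxygen pattern of diene 20, the bis-silyl dienol ether of methyl 2,4-dimethoxyacetoacetate (ketene acetal carbon → C5–OH, C(OMe) → C6, silyl enol ether carbon → C7–OH, CH(OMe) → C8).
2. Key disconnection: C4a–C5 and C8–C8a. Ring A is built last, by formal [4+2] addition of 20 across C5=C6 of the 5-bromo-4-pyranone 15 (ring C already carrying ring B), with loss of HBr and MeOH, to give 23.
3. Ring C (15): C-acylation of the α'-enolate of bromo-enaminone 12 by aroyl chloride 8, then O1–C6 closure with loss of Me2NH. Bromine is put on the three-carbon unit before ring B is present.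
4. Ring B (8) comes from O-benzylisovanillin 1 by Baeyer–Villiger oxidation, benzylation, bromination and carboxylation. Diene 20 comes from methyl methoxyacetate 16 by Claisen self-condensation and two silylations.
5. Order of rings: B (bought) → C (step 8) → A (step 12). Hydrogenolysis of the two benzyl ethers (step 13) ends the route.

Key step: step 12

Remarks on the chemistry:
- 1, 9 and 16 are taken as commercial.
- Bromine is installed at the enaminone stage (step 7), because electrophilic bromination of a finished 2-aryl-3-methoxypyranone would be expected to attack C3' of the trialkoxyphenyl ring in competition with pyranone C5.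
- The neutral pyranone is a weak dienophile, so step 12 activates it as its 4-silyloxypyrylium salt.
- 8 and 20 are used crude.

**Route**

Step 1
Reactants: 1 3-(benzyloxy)-4-methoxybenzaldehyde
Product: 3 3-(benzyloxy)-4-methoxyphenol, via aryl formate 2 (not isolated)
Conditions: mCPBA, CH2Cl2, rt; then K2CO3 (cat.), MeOH, rt
Reagents that add atoms: mCPBA, O=C(OO)c1cccc(Cl)c1
Why: Baeyer–Villiger oxidation, in which the electron-rich aryl group (para-methoxy) migrates to give formate 2, which methanolysis cleaves to the phenol.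

Step 2
Reactants: 3 3-(benzyloxy)-4-methoxyphenol
Product: 4 2,4-bis(benzyloxy)-1-methoxybenzene
Conditions: BnBr, K2CO3, DMF, 60 °C
Reagents that add atoms: benzyl bromide, BrCc1ccccc1
Why: Williamson ether synthesis of a phenoxide with a benzylic bromide.

Step 3
Reactants: 4 2,4-bis(benzyloxy)-1-methoxybenzene
Product: 5 1-bromo-2,4-bis(benzyloxy)-5-methoxybenzene
Conditions: NBS (1.0 equiv), MeCN, 0 °C to rt
Reagents that add atoms: N-bromosuccinimide, O=C1CCC(=O)N1Br
Why: Electrophilic aromatic bromination should go para to the 2-benzyloxy and ortho to the 4-benzyloxy group, since the site between the two benzyloxy groups is hindered and the site ortho to methoxy has only one activating donor.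

Step 4
Reactants: 5 1-bromo-2,4-bis(benzyloxy)-5-methoxybenzene
Product: 7 2,4-bis(benzyloxy)-5-methoxybenzoic acid, via aryllithium 6 (not isolated)
Conditions: n-BuLi, THF, −78 °C; CO2; then 1 M HCl
Reagents that add atoms: carbon dioxide, O=C=O
Why: Lithium–bromine exchange is faster than benzylic deprotonation at −78 °C, and the aryllithium is carboxylated by CO2.

Step 5
Reactants: 7 2,4-bis(benzyloxy)-5-methoxybenzoic acid
Product: 8 2,4-bis(benzyloxy)-5-methoxybenzoyl chloride
Conditions: (COCl)2, DMF (cat.), CH2Cl2, 0 °C to rt; evaporated and used crude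
Reagents that add atoms: oxalyl chloride, O=C(Cl)C(=O)Cl
Why: Acid chloride formation through the Vilsmeier-type chloroiminium ion, conditions that aryl benzyl ethers tolerate.

Step 6
Reactants: 9 N,2-dimethoxy-N-methylacetamide
Product: 11 (E)-4-(dimethylamino)-1-methoxybut-3-en-2-one, via terminal ynone 10 (not isolated)
Conditions: HC≡CMgBr, THF, 0 °C; cold 1 M HCl, extraction (CH2Cl2); then Me2NH (2 M in THF), 0 °C
Reagents that add atoms: ethynylmagnesium bromide, C#C[Mg]Br; dimethylamine, CNC
Why: Weinreb ketone synthesis (the magnesium chelate stops at the ketone stage) gives the terminal ynone, and aza-Michael addition of dimethylamine gives the favoured (E)-enaminone, while the acid quench keeps the liberated N,O-dimethylhydroxylamine protonated in the water layer.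

Step 7
Reactants: 11 (E)-4-(dimethylamino)-1-methoxybut-3-en-2-one
Product: 12 (Z)-3-bromo-4-(dimethylamino)-1-methoxybut-3-en-2-one
Conditions: NBS (1.0 equiv), CH2Cl2, 0 °C
Reagents that add atoms: N-bromosuccinimide, O=C1CCC(=O)N1Br
Why: α-Halogenation of a push–pull enaminone at its single nucleophilic carbon; no arene or 1,3-dicarbonyl unit is present yet, so bromine can only end on the future C5.

Step 8
Reactants: 12 (Z)-3-bromo-4-(dimethylamino)-1-methoxybut-3-en-2-one; 8 2,4-bis(benzyloxy)-5-methoxybenzoyl chloride
Product: 15 2-[2,4-bis(benzyloxy)-5-methoxyphenyl]-5-bromo-3-methoxy-4H-pyran-4-one, via lithium enolate 13 (not isolated), via bromo diketone 14 (not isolated)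
Conditions: 12 (2.1 equiv), LiN(SiMe3)2 (2.1 equiv), THF, −78 °C; 8 (1 equiv), −78 to −20 °C; then TFA, CH2Cl2, rt
Reagents that add atoms: none
Why: Claisen-type C-acylation of the kinetic α'-enolate of a vinylogous amide by an aroyl chloride (the second equivalent of enolate takes up the acidic diketone proton), then acid-promoted 6-endo-trig addition–elimination of the aryl ketone enol oxygen at the enaminone carbon with loss of dimethylamine, the established enolate-acylation and cyclodehydration route to 4-pyranones.

Step 9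
Reactants: 16 methyl methoxyacetate (two molecules)
Product: 17 methyl 2,4-dimethoxy-3-oxobutanoate
Conditions: NaH, THF, 50 °C; then aq. HCl
Reagents that add atoms: none
Why: Claisen self-condensation, driven by deprotonation of the β-keto ester product.

Step 10
Reactants: 17 methyl 2,4-dimethoxy-3-oxobutanoate
Product: 18 methyl 2,4-dimethoxy-3-[(trimethylsilyl)oxy]but-2-enoate
Conditions: Me3SiCl, Et3N, toluene, rt
Reagents that add atoms: chlorotrimethylsilane, C[Si](C)(C)Cl
Why: Soft enolisation and O-silylation of the β-keto ester gives the conjugated silyl enol ether, the first stage of the usual two-stage preparation of 1,3-bis(silyloxy)dienes.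

Step 11
Reactants: 18 methyl 2,4-dimethoxy-3-[(trimethylsilyl)oxy]but-2-enoate
Product: 20 1,2,4-trimethoxy-1,3-bis[(trimethylsilyl)oxy]buta-1,3-diene, via lithium dienolate 19 (not isolated)
Conditions: LiN(i-Pr)2, THF, −78 °C; Me3SiCl, −78 to 0 °C; pentane, filtration under argon; used crude
Reagents that add atoms: chlorotrimethylsilane, C[Si](C)(C)Cl
Why: Kinetic γ-deprotonation of the vinylogous ester and O-silylation of the dienolate, the second stage of the 1,3-bis(silyloxy)diene preparation.

Step 12
Reactants: 15 2-[2,4-bis(benzyloxy)-5-methoxyphenyl]-5-bromo-3-methoxy-4H-pyran-4-one; 20 1,2,4-trimethoxy-1,3-bis[(trimethylsilyl)oxy]buta-1,3-diene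
Product: 23 2-[2,4-bis(benzyloxy)-5-methoxyphenyl]-5,7-dihydroxy-3,6,8-trimethoxy-4H-chromen-4-one, via silyloxypyrylium triflate 21 (not isolated), via bromo cycloadduct 22 (not isolated)
Conditions: Me3SiOTf (1.2 equiv), 2,6-di-tert-butylpyridine (0.2 equiv), CH2Cl2, 0 °C, 1 h; 20 (1.5 equiv), −78 °C to rt; then 1 M HCl, THF, rt
Reagents that add atoms: none
Why: Proposed new method: O-silylation of 15 gives the 4-silyloxypyrylium ion 21, whose only unsubstituted α-carbon, C6, is attacked by the CH(OMe) terminus of 20 (vinylogous Mukaiyama–Michael addition, forming C8–C8a), and the 5-bromo silyl enol ether so formed closes onto the methoxy(silyloxy)carbenium carbon of the side chain (6-(enolexo)-exo-trig, forming C4a–C5) to give the formal [4+2] adduct 22; the closest known reaction types are the halogen-directed cycloaromatisation of 1-alkoxy-1,3-bis(silyloxy)dienes with haloquinones and halo-enones and the silyl triflate-mediated annulation of 4-silyloxybenzopyrylium salts with 2-silyloxydienes, neither shown on a 3-halo-4-pyranone. In the acidic work-up the C5 ketal loses methanol, the C7 silyl enol ether is cleaved and ring A enolises, so that the C4a–Br bond sits on a cyclohexadiene and ionises to an arenium-type cation that loses the C8a proton; the net loss of HBr and MeOH aromatises ring A with 5-OH and 7-OH free and 6-OMe and 8-OMe in place. The stereocentres of 22 (C4a, C5, C8, C8a) need no control because all are erased on aromatisation. The step needs one orientation of the diene, and polarity secures it: the most nucleophilic diene terminus meets C6, the only electrophilic ring carbon not blocked (C2 carries ring B), while bromine marks C5 as the second terminus and serves as the leaving group. Methanol and not silanol should leave from the C5 ketal because the methoxy oxygen is the more basic one and the O–Si bond is broken only by the aqueous acid, which leaves the chelated 5-OH.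

Step 13
Reactants: 23 2-[2,4-bis(benzyloxy)-5-methoxyphenyl]-5,7-dihydroxy-3,6,8-trimethoxy-4H-chromen-4-one
Product: 24 2-(2,4-dihydroxy-5-methoxyphenyl)-5,7-dihydroxy-3,6,8-trimethoxy-4H-chromen-4-one (5,7,2',4'-tetrahydroxy-3,6,8,5'-tetramethoxyflavone)
Conditions: H2 (1 atm), 10% Pd/C, EtOAc–MeOH, rt
Reagents that add atoms: none
Why: Hydrogenolysis of aryl benzyl ethers over Pd/C, under which the tetrasubstituted C2=C3 bond of the chromone and the methyl ethers should stay untouched.

**Compound list**

1 | 3-(benzyloxy)-4-methoxybenzaldehyde (O-benzylisovanillin) | COc1ccc(C=O)cc1OCc1ccccc1 | starting material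
2 | 3-(benzyloxy)-4-methoxyphenyl formate | COc1ccc(OC=O)cc1OCc1ccccc1 | intermediate
3 | 3-(benzyloxy)-4-methoxyphenol | COc1ccc(O)cc1OCc1ccccc1 | intermediate
4 | 2,4-bis(benzyloxy)-1-methoxybenzene | COc1ccc(OCc2ccccc2)cc1OCc1ccccc1 | intermediate
5 | 1-bromo-2,4-bis(benzyloxy)-5-methoxybenzene | COc1cc(Br)c(OCc2ccccc2)cc1OCc1ccccc1 | intermediate
6 | [2,4-bis(benzyloxy)-5-methoxyphenyl]lithium | [Li]c1cc(OC)c(OCc2ccccc2)cc1OCc1ccccc1 | intermediate
7 | 2,4-bis(benzyloxy)-5-methoxybenzoic acid | COc1cc(C(=O)O)c(OCc2ccccc2)cc1OCc1ccccc1 | intermediate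
8 | 2,4-bis(benzyloxy)-5-methoxybenzoyl chloride | COc1cc(C(=O)Cl)c(OCc2ccccc2)cc1OCc1ccccc1 | intermediate
9 | N,2-dimethoxy-N-methylacetamide | COCC(=O)N(C)OC | starting material
10 | 1-methoxybut-3-yn-2-one | COCC(=O)C#C | intermediate
11 | (E)-4-(dimethylamino)-1-methoxybut-3-en-2-one | COCC(=O)/C=C/N(C)C | intermediate
12 | (Z)-3-bromo-4-(dimethylamino)-1-methoxybut-3-en-2-one | COCC(=O)/C(Br)=C/N(C)C | intermediate
13 | lithium (Z)-3-bromo-4-(dimethylamino)-1-methoxybuta-1,3-dien-2-olate (enolate geometry not assigned) | [Li+].COC=C([O-])/C(Br)=C/N(C)C | intermediate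
14 | (Z)-1-[2,4-bis(benzyloxy)-5-methoxyphenyl]-4-bromo-5-(dimethylamino)-2-methoxypent-4-ene-1,3-dione (racemic, enolisable at C2) | COC(C(=O)c1cc(OC)c(OCc2ccccc2)cc1OCc1ccccc1)C(=O)/C(Br)=C/N(C)C | intermediate
15 | 2-[2,4-bis(benzyloxy)-5-methoxyphenyl]-5-bromo-3-methoxy-4H-pyran-4-one | COc1c(-c2cc(OC)c(OCc3ccccc3)cc2OCc2ccccc2)occ(Br)c1=O | intermediate
16 | methyl methoxyacetate | COCC(=O)OC | starting material
17 | methyl 2,4-dimethoxy-3-oxobutanoate (racemic) | COCC(=O)C(OC)C(=O)OC | intermediate
18 | methyl 2,4-dimethoxy-3-[(trimethylsilyl)oxy]but-2-enoate (E/Z mixture) | COCC(O[Si](C)(C)C)=C(OC)C(=O)OC | intermediate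
19 | lithium 1,2,4-trimethoxy-3-[(trimethylsilyl)oxy]buta-1,3-dien-1-olate (geometry not assigned) | [Li+].COC=C(O[Si](C)(C)C)C(OC)=C([O-])OC | intermediate
20 | 1,2,4-trimethoxy-1,3-bis[(trimethylsilyl)oxy]buta-1,3-diene (geometry not assigned) | COC=C(O[Si](C)(C)C)C(OC)=C(OC)O[Si](C)(C)C | intermediate
21 | 2-[2,4-bis(benzyloxy)-5-methoxyphenyl]-5-bromo-3-methoxy-4-[(trimethylsilyl)oxy]pyrylium trifluoromethanesulfonate | COc1c(O[Si](C)(C)C)c(Br)c[o+]c1-c1cc(OC)c(OCc2ccccc2)cc1OCc1ccccc1.[O-]S(=O)(=O)C(F)(F)F | intermediate
22 | 2-[2,4-bis(benzyloxy)-5-methoxyphenyl]-4a-bromo-3,5,6,8-tetramethoxy-5,7-bis[(trimethylsilyl)oxy]-4a,5,8,8a-tetrahydro-4H-chromen-4-one (cis-fused, mixture of diastereomers, configuration not assigned) | COC1=C(c2cc(OC)c(OCc3ccccc3)cc2OCc2ccccc2)OC2C(OC)C(O[Si](C)(C)C)=C(OC)C(OC)(O[Si](C)(C)C)C2(Br)C1=O | intermediate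
23 | 2-[2,4-bis(benzyloxy)-5-methoxyphenyl]-5,7-dihydroxy-3,6,8-trimethoxy-4H-chromen-4-one | COc1cc(-c2oc3c(OC)c(O)c(OC)c(O)c3c(=O)c2OC)c(OCc2ccccc2)cc1OCc1ccccc1 | intermediate
24 | 2-(2,4-dihydroxy-5-methoxyphenyl)-5,7-dihydroxy-3,6,8-trimethoxy-4H-chromen-4-one | COc1cc(-c2oc3c(OC)c(O)c(OC)c(O)c3c(=O)c2OC)c(O)cc1O | target

**Step count**

Total step count: 13. Longest linear sequence: 8 steps (steps 1, 2, 3, 4, 5, 8, 12, 13).

**Steps most likely to fail**

Step 12 (proposed new method). The ring closure may not follow the conjugate addition; the side chain is then released as a β-keto ester and the dihydropyranone simply loses HBr to a 6-substituted pyranone. Bromine may also be transferred as Br+ to excess diene, after which ring C opens. The fallback uses known chemistry only, sets out from 7 and 8, and returns at 23. Acid chloride 8 and acid 7 are joined with pyridine in CH2Cl2 to 2,4-bis(benzyloxy)-5-methoxybenzoic anhydride F1. Phloroglucinol and methoxyacetonitrile give, by Hoesch acylation (ZnCl2, HCl, Et2O, 0 °C; then boiling water), 2-methoxy-1-(2,4,6-trihydroxyphenyl)ethan-1-one F2. Allan–Robinson condensation of F2 with F1 and the sodium salt of 7 (170 °C), followed by brief treatment with KOH in aqueous methanol to cleave O-aroyl groups, should give 2-[2,4-bis(benzyloxy)-5-methoxyphenyl]-5,7-dihydroxy-3-methoxy-4H-chromen-4-one F3. NBS (2 equiv, DMF, 0 °C) should brominate the phloroglucinol-type ring, which is far more nucleophilic than ring B, at C6 and C8 to give 2-[2,4-bis(benzyloxy)-5-methoxyphenyl]-6,8-dibromo-5,7-dihydroxy-3-methoxy-4H-chromen-4-one F4. Ullmann-type methoxylation (NaOMe, CuBr, DMF–MeOH, 110 °C) then replaces both bromines and gives 23, from which step 13 follows.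

Step 8. The bromo-substituted enolate 13 may be acylated on oxygen, or may lose bromide before it is acylated. The fallback reverses the order of bromination and C–C bond formation; it sets out from 11 and 8 and returns at 14. The α'-enolate of the unbrominated enaminone 11 (LiN(SiMe3)2, THF, −78 °C) is acylated with 8 to (E)-1-[2,4-bis(benzyloxy)-5-methoxyphenyl]-5-(dimethylamino)-2-methoxypent-4-ene-1,3-dione F5. NBS (1 equiv, CH2Cl2, −40 °C) should then brominate the enaminone carbon, by far the most nucleophilic site of F5, as in the halogenative cyclisation of o-hydroxyaryl enaminones to 3-halochromones. This gives 14, which is cyclised with TFA as in step 8 to 15.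

Step 6. The small, water-soluble and easily polymerised ynone 10 may be lost on extraction, or may add the liberated N,O-dimethylhydroxylamine in place of dimethylamine. The fallback uses a silyl-capped, isolable ynone; it sets out from 9 and returns at 11. Lithium (trimethylsilyl)acetylide (Me3SiC≡CH, n-BuLi, THF, −78 °C) and 9 give 1-methoxy-4-(trimethylsilyl)but-3-yn-2-one F6, which can be extracted and purified. Me2NH in MeOH should add in conjugate fashion with loss of the silyl group to give 11.

Further compounds
F1 | step 12 | 2,4-bis(benzyloxy)-5-methoxybenzoic anhydride | O=C(OC(=O)c1cc(OC)c(OCc2ccccc2)cc1OCc1ccccc1)c1cc(OC)c(OCc2ccccc2)cc1OCc1ccccc1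
F2 | step 12 | 2-methoxy-1-(2,4,6-trihydroxyphenyl)ethan-1-one | COCC(=O)c1c(O)cc(O)cc1O
F3 | step 12 | 2-[2,4-bis(benzyloxy)-5-methoxyphenyl]-5,7-dihydroxy-3-methoxy-4H-chromen-4-one | COc1cc(-c2oc3cc(O)cc(O)c3c(=O)c2OC)c(OCc2ccccc2)cc1OCc1ccccc1
F4 | step 12 | 2-[2,4-bis(benzyloxy)-5-methoxyphenyl]-6,8-dibromo-5,7-dihydroxy-3-methoxy-4H-chromen-4-one | COc1cc(-c2oc3c(Br)c(O)c(Br)c(O)c3c(=O)c2OC)c(OCc2ccccc2)cc1OCc1ccccc1
F5 | step 8 | (E)-1-[2,4-bis(benzyloxy)-5-methoxyphenyl]-5-(dimethylamino)-2-methoxypent-4-ene-1,3-dione | CN(C)/C=C/C(=O)C(OC)C(=O)c1cc(OC)c(OCc2ccccc2)cc1OCc1ccccc1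
F6 | step 6 | 1-methoxy-4-(trimethylsilyl)but-3-yn-2-one | COCC(=O)C#C[Si](C)(C)C
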